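**Plan**

1. Numbering: lactone O1, C2(=O), C3, C4H2, C5; side chain C1′ (alkylidene CH) to C11′ (carbinol), which carries the butenolide ring.
2. Cuts, in retrosynthetic order: O–Si at C11′; the butenolide ring back to a 3-furyl ring; ring bond C3–C4 of the γ-butyrolactone; ester bond C2–O1; then C2–C3 (carboxylation), C10′–C11′ (allyl plus acyl anion) and C2′–C3′ (propargyl plus allyl), which leaves geraniol, 1-(trimethylsilyl)propyne, 3-furaldehyde and (S)-glyceraldehyde acetonide.
3. Forward: geraniol is functionalised at its E-methyl group and at C1 to give the furan-bearing ynoic acid 18; 18 is esterified with hydroxy tosylate 24; the γ-butyrolactone ring closes at C3–C4; the furan ring is oxidised to the butenolide ring; desilylation ends the route.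
4. Enabling feature: the exocyclic C3=C1′ double bond conjugated with the lactone C2=O, with the hydrogen on C1′ cis to the ring CH2 (C4), is the outcome of syn addition of H–Cu to a C3≡C1′ ynoate followed by stereoretentive attack of C3 on a primary electrophile at C4, with the ester O1–C5 as tether.
5. Stereochemistry: C5 (S) from the chiral pool; C11′ (R) from a Corey–Bakshi–Shibata reduction; 4′E and 8′E from geraniol and an E-selective SeO2 oxidation; 3Z from the key step.

Key step: step 17

Remark: the (S)-aldehyde 19 is taken as a purchasable chiral-pool compound and is used cold and promptly, because α-alkoxy aldehydes of this kind epimerise and oligomerise on standing.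

**Route**

Step 1
Reactants: 1 geraniol
Product: 2 tert-butyl{[(2E)-3,7-dimethylocta-2,6-dien-1-yl]oxy}dimethylsilane
Conditions: TBSCl, imidazole, DMF, 0 °C → rt
Reagents that add atoms: tert-butyldimethylsilyl chloride, CC(C)(C)[Si](C)(C)Cl
Why: Routine silylation of the primary allylic alcohol masks the C10′ oxygen against the oxidant of step 2 and the organolithium of step 4.

Step 2
Reactants: 2 tert-butyl{[(2E)-3,7-dimethylocta-2,6-dien-1-yl]oxy}dimethylsilane
Product: 3 (2E,6E)-8-[(tert-butyldimethylsilyl)oxy]-2,6-dimethylocta-2,6-dien-1-ol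
Conditions: SeO2 (10 mol %), t-BuOOH, salicylic acid (10 mol %), CH2Cl2, 0 °C → rt
Reagents that add atoms: tert-butyl hydroperoxide, CC(C)(C)OO
Why: Catalytic SeO2 allylic oxidation (Riley type, ene reaction then 2,3-sigmatropic shift) attacks the E-methyl group of the terminal, most electron-rich trisubstituted alkene of geranyl ethers, so the E allylic alcohol should form and fix the later C4′=C5′ geometry.

Step 3
Reactants: 3 (2E,6E)-8-[(tert-butyldimethylsilyl)oxy]-2,6-dimethylocta-2,6-dien-1-ol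
Product: 4 {[(2E,6E)-8-bromo-3,7-dimethylocta-2,6-dien-1-yl]oxy}(tert-butyl)dimethylsilane
Conditions: CBr4, PPh3, CH2Cl2, 0 °C
Reagents that add atoms: carbon tetrabromide, BrC(Br)(Br)Br
Why: Appel bromination converts the primary allylic alcohol into the bromide under neutral conditions that leave the silyl ether and both E alkenes alone.

Step 4
Reactants: 4 {[(2E,6E)-8-bromo-3,7-dimethylocta-2,6-dien-1-yl]oxy}(tert-butyl)dimethylsilane; 5 1-(trimethylsilyl)propyne
Product: 7 tert-butyl{[(2E,6E)-3,7-dimethyl-11-(trimethylsilyl)undeca-2,6-dien-10-yn-1-yl]oxy}dimethylsilane, via 3-lithio-1-(trimethylsilyl)propyne 6 (not isolated)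
Conditions: 5, n-BuLi, THF, −78 → −20 °C; then 4, −78 → 0 °C
Reagents that add atoms: none
Why: The silyl-capped propargylic lithium reagent alkylates primary allylic bromides by SN2 at its propargylic terminus, which forms the C2′–C3′ bond and brings in C3, C1′ and C2′ without touching alkene geometry.

Step 5
Reactants: 7 tert-butyl{[(2E,6E)-3,7-dimethyl-11-(trimethylsilyl)undeca-2,6-dien-10-yn-1-yl]oxy}dimethylsilane
Product: 8 [(5E,9E)-11-bromo-5,9-dimethylundeca-5,9-dien-1-yn-1-yl]trimethylsilane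
Conditions: Ph3PBr2, CH2Cl2, 0 °C → rt
Reagents that add atoms: dibromotriphenylphosphorane, BrP(Br)(c1ccccc1)(c1ccccc1)c1ccccc1
Why: Dibromotriphenylphosphorane turns tert-butyldimethylsilyl ethers of primary alcohols directly into bromides through a silyloxyphosphonium ion, so deprotection and activation of C10′ are merged and the C-silyl alkyne is untouched.

Step 6
Reactants: 9 3-furaldehyde
Product: 10 2-(furan-3-yl)-1,3-dithiane
Conditions: propane-1,3-dithiol, BF3·OEt2 (cat.), CH2Cl2, 0 °C → rt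
Reagents that add atoms: propane-1,3-dithiol, SCCCS
Why: Lewis-acid thioacetalisation gives the dithiane that makes the aldehyde carbon (the future C11′) an acyl-anion equivalent (Corey–Seebach umpolung).

Step 7
Reactants: 10 2-(furan-3-yl)-1,3-dithiane; 8 [(5E,9E)-11-bromo-5,9-dimethylundeca-5,9-dien-1-yn-1-yl]trimethylsilane
Product: 12 2-(furan-3-yl)-2-[(2E,6E)-3,7-dimethyl-11-(trimethylsilyl)undeca-2,6-dien-10-yn-1-yl]-1,3-dithiane, via 2-lithio-2-(furan-3-yl)-1,3-dithiane 11 (not isolated)
Conditions: 10, n-BuLi, THF, −40 °C; then 8, −78 → 0 °C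
Reagents that add atoms: none
Why: Corey–Seebach alkylation: the aryl-stabilised dithiane anion forms in preference to ring lithiation of the furan and attacks the primary allylic bromide by SN2, which forms the C10′–C11′ bond.

Step 8
Reactants: 12 2-(furan-3-yl)-2-[(2E,6E)-3,7-dimethyl-11-(trimethylsilyl)undeca-2,6-dien-10-yn-1-yl]-1,3-dithiane
Product: 13 (3E,7E)-1-(furan-3-yl)-4,8-dimethyl-12-(trimethylsilyl)dodeca-3,7-dien-11-yn-1-one
Conditions: MeI, CaCO3, MeCN/H2O (9:1), 40 °C
Reagents that add atoms: water, O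
Why: S-methylation and hydrolysis buffered by CaCO3 unmask the ketone under near-neutral conditions, which should keep the β,γ-alkene out of conjugation and spare the furan.

Step 9
Reactants: 13 (3E,7E)-1-(furan-3-yl)-4,8-dimethyl-12-(trimethylsilyl)dodeca-3,7-dien-11-yn-1-one
Product: 14 (1R,3E,7E)-1-(furan-3-yl)-4,8-dimethyl-12-(trimethylsilyl)dodeca-3,7-dien-11-yn-1-ol
Conditions: (S)-2-methyl-CBS-oxazaborolidine (20 mol %), catecholborane, toluene, −78 °C; then MeOH, aq. NaHCO3
Reagents that add atoms: none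
Why: Corey–Bakshi–Shibata reduction: the (S)-oxazaborolidine should deliver hydride to the ketone face that keeps the 3-furyl group (large) away from the catalyst and the allylic CH2 (small) toward it, which by analogy with aryl alkyl ketones gives the R carbinol at C11′.

Step 10
Reactants: 14 (1R,3E,7E)-1-(furan-3-yl)-4,8-dimethyl-12-(trimethylsilyl)dodeca-3,7-dien-11-yn-1-ol
Product: 15 tert-butyl{[(1R,3E,7E)-1-(furan-3-yl)-4,8-dimethyl-12-(trimethylsilyl)dodeca-3,7-dien-11-yn-1-yl]oxy}dimethylsilane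
Conditions: TBSCl, imidazole, DMF, rt
Reagents that add atoms: tert-butyldimethylsilyl chloride, CC(C)(C)[Si](C)(C)Cl
Why: Silylation protects the secondary hydroxyl, which would otherwise be acylated in step 16 and would quench the alkenylcopper of step 17.

Step 11
Reactants: 15 tert-butyl{[(1R,3E,7E)-1-(furan-3-yl)-4,8-dimethyl-12-(trimethylsilyl)dodeca-3,7-dien-11-yn-1-yl]oxy}dimethylsilane
Product: 16 tert-butyl{[(1R,3E,7E)-1-(furan-3-yl)-4,8-dimethyldodeca-3,7-dien-11-yn-1-yl]oxy}dimethylsilane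
Conditions: K2CO3, MeOH, rt
Reagents that add atoms: none
Why: Carbonate-mediated methanolysis cleaves the C(sp)–Si bond selectively, the O–Si bond of the hindered secondary silyl ether being stable to these conditions.

Step 12
Reactants: 16 tert-butyl{[(1R,3E,7E)-1-(furan-3-yl)-4,8-dimethyldodeca-3,7-dien-11-yn-1-yl]oxy}dimethylsilane
Product: 18 (6E,10E,13R)-13-[(tert-butyldimethylsilyl)oxy]-13-(furan-3-yl)-6,10-dimethyltrideca-6,10-dien-2-ynoic acid, via lithium acetylide 17 (not isolated)
Conditions: n-BuLi (1.05 equiv), THF, −78 °C; then CO2, −78 → 0 °C; then 1 M HCl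
Reagents that add atoms: carbon dioxide, O=C=O
Why: The acetylenic hydrogen is by far the most acidic one, so one equivalent of n-BuLi gives the acetylide, and its carboxylation installs C2 as the 2-ynoic acid.

Step 13
Reactants: 19 (S)-2,2-dimethyl-1,3-dioxolane-4-carbaldehyde; 20 isopropyltriphenylphosphonium iodide
Product: 22 (R)-2,2-dimethyl-4-(2-methylprop-1-en-1-yl)-1,3-dioxolane, via isopropylidenetriphenylphosphorane 21 (not isolated)
Conditions: 20, n-BuLi, THF, 0 °C; then 19, −78 °C → rt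
Reagents that add atoms: none
Why: Wittig olefination with the unstabilised isopropylidene ylide builds the 2-methylprop-1-enyl group on C5 without a geometry issue, and the stereocentre comes unchanged from the chiral pool (the descriptor changes from S to R only through the priority rules).

Step 14
Reactants: 22 (R)-2,2-dimethyl-4-(2-methylprop-1-en-1-yl)-1,3-dioxolane
Product: 23 (R)-4-methylpent-3-ene-1,2-diol
Conditions: AcOH/H2O (4:1), rt
Reagents that add atoms: none
Why: Mild aqueous acid hydrolyses the acetonide, and the conditions are kept mild because the secondary allylic alcohol can ionise.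

Step 15
Reactants: 23 (R)-4-methylpent-3-ene-1,2-diol
Product: 24 (2R)-2-hydroxy-4-methylpent-3-en-1-yl 4-methylbenzenesulfonate
Conditions: TsCl (1.05 equiv), Bu2SnO (2 mol %), Et3N, CH2Cl2, 0 °C
Reagents that add atoms: 4-methylbenzenesulfonyl chloride, Cc1ccc(cc1)S(Cl)(=O)=O
Why: Tin-acetal-catalysed monosulfonylation of 1,2-diols is selective for the primary hydroxyl, which turns C4 into the electrophile and leaves the C5 hydroxyl free.

Step 16
Reactants: 18 (6E,10E,13R)-13-[(tert-butyldimethylsilyl)oxy]-13-(furan-3-yl)-6,10-dimethyltrideca-6,10-dien-2-ynoic acid; 24 (2R)-2-hydroxy-4-methylpent-3-en-1-yl 4-methylbenzenesulfonate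
Product: 25 (2R)-4-methyl-1-(tosyloxy)pent-3-en-2-yl (6E,10E,13R)-13-[(tert-butyldimethylsilyl)oxy]-13-(furan-3-yl)-6,10-dimethyltrideca-6,10-dien-2-ynoate
Conditions: DCC, DMAP (5 mol %), CH2Cl2, −20 → 0 °C
Reagents that add atoms: none
Why: Steglich esterification joins the two fragments through the C2–O1 bond with retention at C5, the acidic 2-ynoic acid being activated under nearly neutral conditions that should not close the hydroxy tosylate to an epoxide.

Step 17
Reactants: 25 (2R)-4-methyl-1-(tosyloxy)pent-3-en-2-yl (6E,10E,13R)-13-[(tert-butyldimethylsilyl)oxy]-13-(furan-3-yl)-6,10-dimethyltrideca-6,10-dien-2-ynoate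
Product: 27 (3Z,5S)-3-[(4E,8E,11R)-11-[(tert-butyldimethylsilyl)oxy]-11-(furan-3-yl)-4,8-dimethylundeca-4,8-dien-1-ylidene]-5-(2-methylprop-1-en-1-yl)dihydrofuran-2(3H)-one, via α-cuprio enoate 26 (not isolated)
Conditions: chloro[1,3-bis(2,6-diisopropylphenyl)imidazol-2-ylidene]copper (10 mol %), NaOtBu (10 mol %), (EtO)2MeSiH (1.1 equiv), CsF (2 equiv), 1,4-dioxane, rt → 45 °C
Reagents that add atoms: none
Why: Proposed new method: the copper hydride generated from the N-heterocyclic-carbene copper fluoride and the silane should add syn across the polarised C3≡C1′ bond of the 2-ynoate, hydride to C1′ and copper to C3, and the C-bound alkenylcopper 26, whose C–Cu σ bond lies in the plane of the conjugated ester, then displaces the primary tosylate at C4 with retention at C3 while CsF returns the copper tosylate to the fluoride. The closest known reaction types are the copper-hydride hydroalkylation of alkynes with alkyl sulfonates through alkenylcopper species, the copper-catalysed borylative cyclisation of alkynes carrying alkyl halides or sulfonates, and the copper-hydride reductive aldol cyclisation of unsaturated esters of hydroxy ketones to β-hydroxy lactones; alkylation of an ynoate α-carbon through its own ester tether has not been shown. The γ-butyrolactone ring closes in the 5-exo-tet mode, open here because the nucleophile is a σ-alkenyl metal and not an enolate π system. No stereocentre is created and C5 (S) is a spectator because the substitution occurs at the neighbouring CH2, but the C3=C1′ geometry is fixed as Z by syn hydrocupration followed by stereoretentive C–C bond formation, which leaves the hydrogen on C1′ cis to C4. The step needs chemoselectivity of Cu–H for the ynoate over the three trisubstituted alkenes, the furan and the allylic C5–O ester, which the polarisation of the ynoate and a near-stoichiometric amount of silane should secure, and it needs a two-electron closure, for which a sulfonate was chosen because a radical at C4 would be a β-acyloxy homoallyl radical prone to 1,2-shifts.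

Step 18
Reactants: 27 (3Z,5S)-3-[(4E,8E,11R)-11-[(tert-butyldimethylsilyl)oxy]-11-(furan-3-yl)-4,8-dimethylundeca-4,8-dien-1-ylidene]-5-(2-methylprop-1-en-1-yl)dihydrofuran-2(3H)-one
Product: 31 (3Z,5S)-3-[(4E,8E,11R)-11-[(tert-butyldimethylsilyl)oxy]-4,8-dimethyl-11-(5-oxo-2,5-dihydrofuran-3-yl)undeca-4,8-dien-1-ylidene]-5-(2-methylprop-1-en-1-yl)dihydrofuran-2(3H)-one, via furan endoperoxide 28 (not isolated), via γ-hydroxybutenolide 29 (not isolated), via ring-opened sodium hydroxy enoate 30 (not isolated)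
Conditions: O2, hν (visible), tetraphenylporphyrin (cat.), i-Pr2NEt, CH2Cl2, −78 °C; then NaBH4, EtOH, −20 → 0 °C; then 1 M HCl
Reagents that add atoms: dioxygen, O=O
Why: Singlet oxygen adds across the furan in a (4+2) cycloaddition, the hindered amine removes the bridgehead hydrogen remote from the C11′ branch so that the carbonyl ends up there, and borohydride reduction of the masked aldehyde with acid relactonisation gives the 4-substituted furan-2(5H)-one; the furan should react with singlet oxygen faster than the trisubstituted alkenes, and the electron-poor alkylidene lactone is inert to it.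

Step 19
Reactants: 31 (3Z,5S)-3-[(4E,8E,11R)-11-[(tert-butyldimethylsilyl)oxy]-4,8-dimethyl-11-(5-oxo-2,5-dihydrofuran-3-yl)undeca-4,8-dien-1-ylidene]-5-(2-methylprop-1-en-1-yl)dihydrofuran-2(3H)-one
Product: 32 (3Z,5S)-3-[(4E,8E,11R)-11-hydroxy-4,8-dimethyl-11-(5-oxo-2,5-dihydrofuran-3-yl)undeca-4,8-dien-1-ylidene]-5-(2-methylprop-1-en-1-yl)dihydrofuran-2(3H)-one
Conditions: HF·pyridine, pyridine, THF, 0 °C → rt
Reagents that add atoms: none
Why: Buffered HF·pyridine cleaves the secondary silyl ether without base, which should spare both lactones, the allylic C5–O bond and the Z alkylidene geometry.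

**Compound list**

1 | geraniol, (2E)-3,7-dimethylocta-2,6-dien-1-ol | CC(C)=CCC/C(C)=C/CO | starting material
2 | tert-butyl{[(2E)-3,7-dimethylocta-2,6-dien-1-yl]oxy}dimethylsilane | CC(C)=CCC/C(C)=C/CO[Si](C)(C)C(C)(C)C | intermediate
3 | (2E,6E)-8-[(tert-butyldimethylsilyl)oxy]-2,6-dimethylocta-2,6-dien-1-ol | OC/C(C)=C/CC/C(C)=C/CO[Si](C)(C)C(C)(C)C | intermediate
4 | {[(2E,6E)-8-bromo-3,7-dimethylocta-2,6-dien-1-yl]oxy}(tert-butyl)dimethylsilane | BrC/C(C)=C/CC/C(C)=C/CO[Si](C)(C)C(C)(C)C | intermediate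
5 | 1-(trimethylsilyl)propyne | CC#C[Si](C)(C)C | starting material
6 | 3-lithio-1-(trimethylsilyl)propyne | [Li]CC#C[Si](C)(C)C | intermediate
7 | tert-butyl{[(2E,6E)-3,7-dimethyl-11-(trimethylsilyl)undeca-2,6-dien-10-yn-1-yl]oxy}dimethylsilane | C[Si](C)(C)C#CCC/C(C)=C/CC/C(C)=C/CO[Si](C)(C)C(C)(C)C | intermediate
8 | [(5E,9E)-11-bromo-5,9-dimethylundeca-5,9-dien-1-yn-1-yl]trimethylsilane | C[Si](C)(C)C#CCC/C(C)=C/CC/C(C)=C/CBr | intermediate
9 | 3-furaldehyde (furan-3-carbaldehyde) | O=Cc1ccoc1 | starting material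
10 | 2-(furan-3-yl)-1,3-dithiane | C1CSC(SC1)c1ccoc1 | intermediate
11 | 2-lithio-2-(furan-3-yl)-1,3-dithiane | [Li]C1(SCCCS1)c1ccoc1 | intermediate
12 | 2-(furan-3-yl)-2-[(2E,6E)-3,7-dimethyl-11-(trimethylsilyl)undeca-2,6-dien-10-yn-1-yl]-1,3-dithiane | C[Si](C)(C)C#CCC/C(C)=C/CC/C(C)=C/CC1(SCCCS1)c1ccoc1 | intermediate
13 | (3E,7E)-1-(furan-3-yl)-4,8-dimethyl-12-(trimethylsilyl)dodeca-3,7-dien-11-yn-1-one | C[Si](C)(C)C#CCC/C(C)=C/CC/C(C)=C/CC(=O)c1ccoc1 | intermediate
14 | (1R,3E,7E)-1-(furan-3-yl)-4,8-dimethyl-12-(trimethylsilyl)dodeca-3,7-dien-11-yn-1-ol | C[Si](C)(C)C#CCC/C(C)=C/CC/C(C)=C/C[C@@H](O)c1ccoc1 | intermediate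
15 | tert-butyl{[(1R,3E,7E)-1-(furan-3-yl)-4,8-dimethyl-12-(trimethylsilyl)dodeca-3,7-dien-11-yn-1-yl]oxy}dimethylsilane | C[Si](C)(C)C#CCC/C(C)=C/CC/C(C)=C/C[C@@H](O[Si](C)(C)C(C)(C)C)c1ccoc1 | intermediate
16 | tert-butyl{[(1R,3E,7E)-1-(furan-3-yl)-4,8-dimethyldodeca-3,7-dien-11-yn-1-yl]oxy}dimethylsilane | C#CCC/C(C)=C/CC/C(C)=C/C[C@@H](O[Si](C)(C)C(C)(C)C)c1ccoc1 | intermediate
17 | lithium acetylide of 16 | [Li]C#CCC/C(C)=C/CC/C(C)=C/C[C@@H](O[Si](C)(C)C(C)(C)C)c1ccoc1 | intermediate
18 | (6E,10E,13R)-13-[(tert-butyldimethylsilyl)oxy]-13-(furan-3-yl)-6,10-dimethyltrideca-6,10-dien-2-ynoic acid | OC(=O)C#CCC/C(C)=C/CC/C(C)=C/C[C@@H](O[Si](C)(C)C(C)(C)C)c1ccoc1 | intermediate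
19 | (S)-2,2-dimethyl-1,3-dioxolane-4-carbaldehyde [(S)-glyceraldehyde acetonide] | O=C[C@@H]1COC(C)(C)O1 | starting material
20 | isopropyltriphenylphosphonium iodide | CC(C)[P+](c1ccccc1)(c1ccccc1)c1ccccc1.[I-] | starting material
21 | isopropylidenetriphenylphosphorane | CC(C)=P(c1ccccc1)(c1ccccc1)c1ccccc1 | intermediate
22 | (R)-2,2-dimethyl-4-(2-methylprop-1-en-1-yl)-1,3-dioxolane | CC(C)=C[C@@H]1COC(C)(C)O1 | intermediate
23 | (R)-4-methylpent-3-ene-1,2-diol | CC(C)=C[C@@H](O)CO | intermediate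
24 | (2R)-2-hydroxy-4-methylpent-3-en-1-yl 4-methylbenzenesulfonate | CC(C)=C[C@@H](O)COS(=O)(=O)c1ccc(C)cc1 | intermediate
25 | (2R)-4-methyl-1-(tosyloxy)pent-3-en-2-yl (6E,10E,13R)-13-[(tert-butyldimethylsilyl)oxy]-13-(furan-3-yl)-6,10-dimethyltrideca-6,10-dien-2-ynoate | CC(C)=C[C@H](COS(=O)(=O)c1ccc(C)cc1)OC(=O)C#CCC/C(C)=C/CC/C(C)=C/C[C@@H](O[Si](C)(C)C(C)(C)C)c1ccoc1 | intermediate
26 | α-cuprio enoate: 25 after syn addition of H–Cu, [1,3-bis(2,6-diisopropylphenyl)imidazol-2-ylidene]copper on C3 and the new hydrogen on C1′ cis to copper | CC(C)=C[C@H](COS(=O)(=O)c1ccc(C)cc1)OC(=O)/C(=C\CC/C(C)=C/CC/C(C)=C/C[C@@H](O[Si](C)(C)C(C)(C)C)c1ccoc1)[Cu-]c1n(-c2c(C(C)C)cccc2C(C)C)cc[n+]1-c1c(C(C)C)cccc1C(C)C | intermediate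
27 | (3Z,5S)-3-[(4E,8E,11R)-11-[(tert-butyldimethylsilyl)oxy]-11-(furan-3-yl)-4,8-dimethylundeca-4,8-dien-1-ylidene]-5-(2-methylprop-1-en-1-yl)dihydrofuran-2(3H)-one | CC(C)=C[C@@H]1C/C(=C/CC/C(C)=C/CC/C(C)=C/C[C@@H](O[Si](C)(C)C(C)(C)C)c2ccoc2)C(=O)O1 | intermediate
28 | furan endoperoxide of 27 (2,3,7-trioxabicyclo[2.2.1]hept-5-ene carrying the chain on C5) | CC(C)=C[C@@H]1C/C(=C/CC/C(C)=C/CC/C(C)=C/C[C@@H](O[Si](C)(C)C(C)(C)C)C2=CC3OOC2O3)C(=O)O1 | intermediate
29 | γ-hydroxybutenolide: as 27 with a 2-hydroxy-5-oxo-2,5-dihydrofuran-3-yl group on C11′ (both hemiacetal epimers) | CC(C)=C[C@@H]1C/C(=C/CC/C(C)=C/CC/C(C)=C/C[C@@H](O[Si](C)(C)C(C)(C)C)C2=CC(=O)OC2O)C(=O)O1 | intermediate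
30 | ring-opened sodium hydroxy enoate (CH2OH cis to the carboxylate) | CC(C)=C[C@@H]1C/C(=C/CC/C(C)=C/CC/C(C)=C/C[C@@H](O[Si](C)(C)C(C)(C)C)/C(CO)=C/C(=O)[O-])C(=O)O1.[Na+] | intermediate
31 | (3Z,5S)-3-[(4E,8E,11R)-11-[(tert-butyldimethylsilyl)oxy]-4,8-dimethyl-11-(5-oxo-2,5-dihydrofuran-3-yl)undeca-4,8-dien-1-ylidene]-5-(2-methylprop-1-en-1-yl)dihydrofuran-2(3H)-one | CC(C)=C[C@@H]1C/C(=C/CC/C(C)=C/CC/C(C)=C/C[C@@H](O[Si](C)(C)C(C)(C)C)C2=CC(=O)OC2)C(=O)O1 | intermediate
32 | (3Z,5S)-3-[(4E,8E,11R)-11-hydroxy-4,8-dimethyl-11-(5-oxo-2,5-dihydrofuran-3-yl)undeca-4,8-dien-1-ylidene]-5-(2-methylprop-1-en-1-yl)dihydrofuran-2(3H)-one | CC(C)=C[C@@H]1C/C(=C/CC/C(C)=C/CC/C(C)=C/C[C@@H](O)C2=CC(=O)OC2)C(=O)O1 | target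

**Count and risks**

Total step count: 19. Longest linear sequence: 15 steps (steps 1 to 5, 7 to 12 and 16 to 19).

The three steps most likely to fail:

Step 17 (the proposed new method). The ring closure may be outrun by silyl transfer from the silane to the copper allenolate, which would give uncyclised enoate after work-up. O-alkylation to a cyclic ketene acetal, loss of alkene geometry through the allenolate and further reduction of the product by Cu–H are the other ways it may go wrong. The fallback uses known chemistry, sets out from 16 and 24 and comes back at 27. K2CO3 in methanol closes 24 to (R)-2-(2-methylprop-1-en-1-yl)oxirane F1. The lithium acetylide 17, made from 16 with n-BuLi, opens F1 at its CH2 terminus in THF/DMPU to give the homopropargylic alcohol F2. Hydroxyl-directed trans-hydrostannation (Bu3SnH, [(C5Me5)RuCl]4, CH2Cl2) places tin on the alkyne carbon nearer the hydroxyl and hydrogen anti to it, giving the (Z)-alkenylstannane F3. Iodine in CH2Cl2 at −78 °C exchanges tin for iodine with retention, giving the (Z)-alkenyl iodide F4. Carbonylative lactonisation (CO 1 atm, PdCl2(PPh3)2, Et3N, THF, 50 °C) then inserts C2 between C3 and the C5 oxygen and should deliver 27 with the same Z geometry.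

Step 18. Ene reaction of singlet oxygen at the three trisubstituted alkenes may compete with the cycloaddition to the furan, and borohydride may add in a conjugate sense to the α-alkylidene lactone or open it. The fallback moves the ring oxygenation ahead of the ring closure; it sets out from 18 and 24 and comes back at 31. Photooxygenation of 18 under the conditions of step 18 gives the furan endoperoxide acid F5 and from it the γ-hydroxybutenolide acid F6. NaBH4 gives the ring-opened disodium hydroxy enoate F7, and acidification gives the butenolide acid F8. Steglich esterification of F8 with 24 gives the butenolide ester F9. The copper hydride ring closure of step 17 (through the alkenylcopper F10) then gives 31; it relies on the ynoate reacting faster with Cu–H than the hindered β,β-disubstituted butenolide.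

Step 5. The direct exchange of Si–O for C–Br on an allylic silyl ether may stall, or the bromide may transpose to the tertiary allylic position, or adventitious HBr may add to the trisubstituted alkenes. The fallback separates unmasking from activation; it sets out from 7 and comes back at 8. Pyridinium p-toluenesulfonate in methanol frees the primary allylic alcohol (2E,6E)-3,7-dimethyl-11-(trimethylsilyl)undeca-2,6-dien-10-yn-1-ol F11 without touching the alkynylsilane. An Appel bromination (CBr4, PPh3, CH2Cl2, −20 °C) then gives 8.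

**Further compounds**

F1 | step 17 | (R)-2-(2-methylprop-1-en-1-yl)oxirane | CC(C)=C[C@@H]1CO1
F2 | step 17 | (4S,10E,14E,17R)-17-[(tert-butyldimethylsilyl)oxy]-17-(furan-3-yl)-2,10,14-trimethylheptadeca-2,10,14-trien-6-yn-4-ol | CC(C)=C[C@@H](O)CC#CCC/C(C)=C/CC/C(C)=C/C[C@@H](O[Si](C)(C)C(C)(C)C)c1ccoc1
F3 | step 17 | (4S,6Z,10E,14E,17R)-17-[(tert-butyldimethylsilyl)oxy]-17-(furan-3-yl)-2,10,14-trimethyl-6-(tributylstannyl)heptadeca-2,6,10,14-tetraen-4-ol | CC(C)=C[C@@H](O)C/C(=C/CC/C(C)=C/CC/C(C)=C/C[C@@H](O[Si](C)(C)C(C)(C)C)c1ccoc1)[Sn](CCCC)(CCCC)CCCC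
F4 | step 17 | (4S,6Z,10E,14E,17R)-17-[(tert-butyldimethylsilyl)oxy]-17-(furan-3-yl)-6-iodo-2,10,14-trimethylheptadeca-2,6,10,14-tetraen-4-ol | CC(C)=C[C@@H](O)C/C(I)=C/CC/C(C)=C/CC/C(C)=C/C[C@@H](O[Si](C)(C)C(C)(C)C)c1ccoc1
F5 | step 18 | furan endoperoxide of acid 18 | OC(=O)C#CCC/C(C)=C/CC/C(C)=C/C[C@@H](O[Si](C)(C)C(C)(C)C)C1=CC2OOC1O2
F6 | step 18 | (6E,10E,13R)-13-[(tert-butyldimethylsilyl)oxy]-13-(2-hydroxy-5-oxo-2,5-dihydrofuran-3-yl)-6,10-dimethyltrideca-6,10-dien-2-ynoic acid | OC(=O)C#CCC/C(C)=C/CC/C(C)=C/C[C@@H](O[Si](C)(C)C(C)(C)C)C1=CC(=O)OC1O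
F7 | step 18 | ring-opened disodium hydroxy enoate of F6 (CH2OH cis to the enoate carboxylate) | [Na+].[Na+].[O-]C(=O)C#CCC/C(C)=C/CC/C(C)=C/C[C@@H](O[Si](C)(C)C(C)(C)C)/C(CO)=C/C(=O)[O-]
F8 | step 18 | (6E,10E,13R)-13-[(tert-butyldimethylsilyl)oxy]-6,10-dimethyl-13-(5-oxo-2,5-dihydrofuran-3-yl)trideca-6,10-dien-2-ynoic acid | OC(=O)C#CCC/C(C)=C/CC/C(C)=C/C[C@@H](O[Si](C)(C)C(C)(C)C)C1=CC(=O)OC1
F9 | step 18 | (2R)-4-methyl-1-(tosyloxy)pent-3-en-2-yl ester of F8 | CC(C)=C[C@H](COS(=O)(=O)c1ccc(C)cc1)OC(=O)C#CCC/C(C)=C/CC/C(C)=C/C[C@@H](O[Si](C)(C)C(C)(C)C)C1=CC(=O)OC1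
F10 | step 18 | alkenylcopper from F9 (copper with its carbene ligand on C3, new hydrogen on C1′ cis to copper) | CC(C)=C[C@H](COS(=O)(=O)c1ccc(C)cc1)OC(=O)/C(=C\CC/C(C)=C/CC/C(C)=C/C[C@@H](O[Si](C)(C)C(C)(C)C)C1=CC(=O)OC1)[Cu-]c1n(-c2c(C(C)C)cccc2C(C)C)cc[n+]1-c1c(C(C)C)cccc1C(C)C
F11 | step 5 | (2E,6E)-3,7-dimethyl-11-(trimethylsilyl)undeca-2,6-dien-10-yn-1-ol | C[Si](C)(C)C#CCC/C(C)=C/CC/C(C)=C/CO
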